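**Assumptions:** locants C1–C15 follow germacrane numbering (lactone oxygen on C6, esters on C3 and C8, oxirane C1–C10). For each chiral ligand, the antipode that gives the stated configuration is used and its sense is confirmed by Mosher analysis on the first run.

## Retrosynthetic overview

1. The C1–C10 oxirane goes in last (peracid, outer face of the E olefin). The C8 ester comes from Mitsunobu inversion of an 8α-alcohol with (2R,3S)-2,3-dimethyloxirane-2-carboxylic acid, itself from Sharpless epoxidation of tiglyl alcohol.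
2. Key disconnection C7–C8: the β-carbon of a 3-(bromomethyl)butenolide is made nucleophilic as its allylchromium (a lactone homoenolate equivalent) and attacks the C8 aldehyde. This closes the ten-membered ring, creates the α-methylene lactone and sets C7 and C8 in one step.
3. The bromobutenolide comes from ring-closing metathesis of a 2-(bromomethyl)acrylate of a C6 vinyl carbinol, made by Nozaki–Hiyama–Kishi coupling of a Z vinyl iodide with acrolein.
4. The Z iodide (C3 centre, C4=C5 geometry) comes from anti-carbomagnesiation/iodination of a propargylic alcohol made by asymmetric alkynylation. The E C1=C10 olefin comes from carboalumination of a butynyl silyl ether and oxirane opening.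
5. Ring order: butenolide, then the ten-membered carbocycle (the butenolide becomes the α-methylene-γ-butyrolactone), then the C1–C10 oxirane.

## Route

Step 1
Reactants: 1 tert-butyl(but-3-yn-1-yloxy)dimethylsilane; 2 oxirane
Product: 5 (3E)-6-[(tert-butyldimethylsilyl)oxy]-4-methylhex-3-en-1-ol, via vinylalane 3 (not isolated), via lithium alanate 4 (not isolated)
Conditions: AlMe3, Cp2ZrCl2 (25 mol%), CH2Cl2, 0 °C → rt; n-BuLi, THF, −78 °C; oxirane, −78 °C → rt; H2O
Reagents that add atoms: trimethylaluminium, C[Al](C)C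
Why: Negishi zirconium-catalysed carboalumination adds methyl and aluminium syn across the terminal alkyne (methyl on the internal carbon), and the ate complex opens oxirane with retention, fixing the E C1=C10 olefin.

Step 2
Reactants: 5 (3E)-6-[(tert-butyldimethylsilyl)oxy]-4-methylhex-3-en-1-ol
Product: 6 (3E)-6-[(tert-butyldimethylsilyl)oxy]-4-methylhex-3-enal
Conditions: Dess–Martin periodinane, NaHCO3, CH2Cl2, 0 °C; used crude
Reagents that add atoms: none
Why: Buffered Dess–Martin oxidation gives the β,γ-unsaturated aldehyde without migration of the olefin into conjugation.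

Step 3
Reactants: 6 (3E)-6-[(tert-butyldimethylsilyl)oxy]-4-methylhex-3-enal; 7 ethynyltrimethylsilane
Product: 9 (3S,5E)-8-[(tert-butyldimethylsilyl)oxy]-6-methyloct-5-en-1-yn-3-ol, via zinc alkoxide 8 (not isolated)
Conditions: (R,R)-ProPhenol (20 mol%), ZnMe2, Ph3P=O (40 mol%), toluene, 4 °C; then K2CO3, MeOH, rt
Reagents that add atoms: none
Why: Trost ProPhenol zinc-acetylide addition sets C3 by catalyst control (3S), and methanolysis removes the C-silyl group in the same flask.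

Step 4
Reactants: 9 (3S,5E)-8-[(tert-butyldimethylsilyl)oxy]-6-methyloct-5-en-1-yn-3-ol
Product: 12 (1Z,3S,5E)-8-[(tert-butyldimethylsilyl)oxy]-1-iodo-2,6-dimethylocta-1,5-dien-3-yl 2-methylpropanoate, via vinylmagnesium 10 (not isolated), via iodo alkoxide 11 (not isolated)
Conditions: MeMgBr (3 equiv), CuI (20 mol%), THF, −10 °C → rt; I2, −78 → 0 °C; (iPrCO)2O, DMAP (cat.), 0 °C → rt
Reagents that add atoms: methylmagnesium bromide, C[Mg]Br; iodine, II; 2-methylpropanoic anhydride, CC(C)C(=O)OC(=O)C(C)C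
Why: Copper-catalysed anti-carbomagnesiation of the propargylic alkoxide (Duboudin type) puts methyl on the proximal carbon and magnesium on the terminal carbon cis to the carbinol, so iodinolysis gives the Z iodide that fixes the C4=C5 geometry, and the magnesium alkoxide is acylated in situ.

Step 5
Reactants: 12 (1Z,3S,5E)-8-[(tert-butyldimethylsilyl)oxy]-1-iodo-2,6-dimethylocta-1,5-dien-3-yl 2-methylpropanoate; 13 prop-2-enal
Product: 14 (3S,4Z,6S,8E)-11-[(tert-butyldimethylsilyl)oxy]-3-hydroxy-5,9-dimethylundeca-1,4,8-trien-6-yl 2-methylpropanoate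
Conditions: CrCl2 (10 mol%), Kishi oxazoline–sulfonamide ligand (12 mol%), Et3N; NiCl2·(2,9-dimethyl-1,10-phenanthroline) (2 mol%), Mn, Cp2ZrCl2, LiCl, MeCN, rt
Reagents that add atoms: none
Why: Catalytic asymmetric Nozaki–Hiyama–Kishi coupling: nickel activates the vinyl iodide with retention of the Z geometry, and the ligated trivalent chromium alkenyl adds 1,2 to acrolein under ligand control to set C6 (3S in the name of 14); the ester is tolerated.

Step 6
Reactants: 14 (3S,4Z,6S,8E)-11-[(tert-butyldimethylsilyl)oxy]-3-hydroxy-5,9-dimethylundeca-1,4,8-trien-6-yl 2-methylpropanoate; 15 2-(bromomethyl)prop-2-enoic acid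
Product: 16 (3S,4Z,6S,8E)-11-[(tert-butyldimethylsilyl)oxy]-5,9-dimethyl-6-[(2-methylpropanoyl)oxy]undeca-1,4,8-trien-3-yl 2-(bromomethyl)prop-2-enoate
Conditions: N,N'-diisopropylcarbodiimide, DMAP (5 mol%), CH2Cl2, 0 °C
Reagents that add atoms: none
Why: Steglich esterification of the only free hydroxyl with retention at C6; low temperature and low DMAP loading spare the allylic bromide.

Step 7
Reactants: 16 (3S,4Z,6S,8E)-11-[(tert-butyldimethylsilyl)oxy]-5,9-dimethyl-6-[(2-methylpropanoyl)oxy]undeca-1,4,8-trien-3-yl 2-(bromomethyl)prop-2-enoate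
Product: 17 (1Z,3S,5E)-1-[(2R)-4-(bromomethyl)-5-oxo-2,5-dihydrofuran-2-yl]-8-[(tert-butyldimethylsilyl)oxy]-2,6-dimethylocta-1,5-dien-3-yl 2-methylpropanoate
Conditions: second-generation Grubbs catalyst (5–10 mol%), toluene (0.005 M), 70 °C
Reagents that add atoms: none
Why: Ring-closing metathesis: the ruthenium carbene forms at the monosubstituted vinyl group and closes the five-membered ring onto the acrylate, while the two trisubstituted olefins do not compete and C6 is untouched.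

Step 8
Reactants: 17 (1Z,3S,5E)-1-[(2R)-4-(bromomethyl)-5-oxo-2,5-dihydrofuran-2-yl]-8-[(tert-butyldimethylsilyl)oxy]-2,6-dimethylocta-1,5-dien-3-yl 2-methylpropanoate
Product: 18 (1Z,3S,5E)-1-[(2R)-4-(bromomethyl)-5-oxo-2,5-dihydrofuran-2-yl]-8-hydroxy-2,6-dimethylocta-1,5-dien-3-yl 2-methylpropanoate
Conditions: HF (48% aq.), MeCN, 0 °C
Reagents that add atoms: none
Why: Acidic, non-nucleophilic desilylation of the primary silyl ether; no base touches the allylic bromide or the epimerisable γ-position of the butenolide.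

Step 9
Reactants: 18 (1Z,3S,5E)-1-[(2R)-4-(bromomethyl)-5-oxo-2,5-dihydrofuran-2-yl]-8-hydroxy-2,6-dimethylocta-1,5-dien-3-yl 2-methylpropanoate
Product: 19 (1Z,3S,5E)-1-[(2R)-4-(bromomethyl)-5-oxo-2,5-dihydrofuran-2-yl]-2,6-dimethyl-8-oxoocta-1,5-dien-3-yl 2-methylpropanoate
Conditions: Dess–Martin periodinane, NaHCO3, CH2Cl2, 0 °C; used at once
Reagents that add atoms: none
Why: Neutral Dess–Martin oxidation to the β,γ-unsaturated aldehyde; nothing else is oxidisable.

Step 10 (key step)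
Reactants: 19 (1Z,3S,5E)-1-[(2R)-4-(bromomethyl)-5-oxo-2,5-dihydrofuran-2-yl]-2,6-dimethyl-8-oxoocta-1,5-dien-3-yl 2-methylpropanoate
Product: 21 (3aR,4S,6E,9S,10Z,11aR)-4-hydroxy-6,10-dimethyl-3-methylidene-2-oxo-2,3,3a,4,5,8,9,11a-octahydrocyclodeca[b]furan-9-yl 2-methylpropanoate, via allylchromium 20 (not isolated)
Conditions: CrCl2 (10 equiv), THF/DMF 10:1, syringe-pump addition of 19 over 12 h to 0.002 M, rt; H2O
Reagents that add atoms: none
Why: Proposed new method: divalent chromium inserts into the allylic C–Br bond to give a trivalent allylchromium whose γ-carbon (C7, the normally electrophilic β-carbon of the butenolide) attacks the C8 aldehyde in an intramolecular Nozaki–Hiyama-type allylation, the exocyclic methylene forming by allylic transposition; attack anti to the C6 alkenyl group gives the trans lactone (7R), and the closed chair with the E-locked allyl unit and C9 equatorial gives the 7,8-anti (8S, 8α) alcohol. The closest known reactions are intermolecular Barbier allylations of 5-substituted 3-(bromomethyl)butenolides and chromium-mediated ten-membered ring closures of ω-formyl 2-(bromomethyl)acrylates.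

Step 11
Reactants: 22 (2E)-2-methylbut-2-en-1-ol
Product: 23 [(2S,3S)-2,3-dimethyloxiran-2-yl]methanol
Conditions: Ti(OiPr)4 (10 mol%), L-(+)-diisopropyl tartrate (12 mol%), t-BuOOH, 4 Å MS, CH2Cl2, −20 °C; non-aqueous work-up
Reagents that add atoms: tert-butyl hydroperoxide, CC(C)(C)OO
Why: Sharpless asymmetric epoxidation; L-(+)-tartrate delivers oxygen to the same face as for E-crotyl-type alcohols, giving the (2S,3S) epoxy alcohol with the two methyls cis.

Step 12
Reactants: 23 [(2S,3S)-2,3-dimethyloxiran-2-yl]methanol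
Product: 24 (2R,3S)-2,3-dimethyloxirane-2-carboxylic acid
Conditions: TEMPO (20 mol%), PhI(OAc)2 (2.2 equiv), MeCN/H2O 1:1, rt
Reagents that add atoms: water, O
Why: Oxoammonium oxidation through the aldehyde hydrate to the acid leaves the oxirane intact; the C2 descriptor changes from S to R only through CIP priorities.

Step 13
Reactants: 21 (3aR,4S,6E,9S,10Z,11aR)-4-hydroxy-6,10-dimethyl-3-methylidene-2-oxo-2,3,3a,4,5,8,9,11a-octahydrocyclodeca[b]furan-9-yl 2-methylpropanoate; 24 (2R,3S)-2,3-dimethyloxirane-2-carboxylic acid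
Product: 25 (3aR,4R,6E,9S,10Z,11aR)-6,10-dimethyl-3-methylidene-9-[(2-methylpropanoyl)oxy]-2-oxo-2,3,3a,4,5,8,9,11a-octahydrocyclodeca[b]furan-4-yl (2R,3S)-2,3-dimethyloxirane-2-carboxylate
Conditions: PPh3, diisopropyl azodicarboxylate, toluene, 0 °C → rt
Reagents that add atoms: none
Why: Mitsunobu esterification displaces the activated C8 oxygen by the carboxylate with SN2 inversion, turning the 8S alcohol into the required 8R ester; the acid (pKa about 3.5) is a good partner and its stereocentres are untouched.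

Step 14
Reactants: 25 (3aR,4R,6E,9S,10Z,11aR)-6,10-dimethyl-3-methylidene-9-[(2-methylpropanoyl)oxy]-2-oxo-2,3,3a,4,5,8,9,11a-octahydrocyclodeca[b]furan-4-yl (2R,3S)-2,3-dimethyloxirane-2-carboxylate
Product: 26 (1R,2R,4R,6R,8S,9Z,11R)-4,9-dimethyl-14-methylidene-8-[(2-methylpropanoyl)oxy]-13-oxo-5,12-dioxatricyclo[9.3.0.0(4,6)]tetradec-9-en-2-yl (2R,3S)-2,3-dimethyloxirane-2-carboxylate (CNP0117882.3)
Conditions: mCPBA (1.1 equiv), NaHCO3, CH2Cl2, 0 °C
Reagents that add atoms: 3-chloroperoxybenzoic acid, OOC(=O)c1cccc(Cl)c1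
Why: Prilezhaev epoxidation picks the only electron-rich olefin (C4=C5 is deactivated by two allylic acyloxy groups, the methylene lactone is electron-poor) and attacks the outer face of the E C1=C10 bond, giving the trans 1β,10α (1R,10R) oxirane.

## Compound list

1 | tert-butyl(but-3-yn-1-yloxy)dimethylsilane | C#CCCO[Si](C)(C)C(C)(C)C | starting material
2 | oxirane | C1CO1 | starting material
3 | [(1E)-4-[(tert-butyldimethylsilyl)oxy]-2-methylbut-1-en-1-yl]dimethylalane | C[Al](C)/C=C(\C)CCO[Si](C)(C)C(C)(C)C | intermediate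
4 | lithium butyl[(1E)-4-[(tert-butyldimethylsilyl)oxy]-2-methylbut-1-en-1-yl]dimethylaluminate | [Li+].CCCC[Al-](C)(C)/C=C(\C)CCO[Si](C)(C)C(C)(C)C | intermediate
5 | (3E)-6-[(tert-butyldimethylsilyl)oxy]-4-methylhex-3-en-1-ol | OCC/C=C(\C)CCO[Si](C)(C)C(C)(C)C | intermediate
6 | (3E)-6-[(tert-butyldimethylsilyl)oxy]-4-methylhex-3-enal | O=CC/C=C(\C)CCO[Si](C)(C)C(C)(C)C | intermediate
7 | ethynyltrimethylsilane | C#C[Si](C)(C)C | starting material
8 | methylzinc alkoxide of (3S,5E)-8-[(tert-butyldimethylsilyl)oxy]-6-methyl-1-(trimethylsilyl)oct-5-en-1-yn-3-ol | C[Si](C)(C)C#C[C@@H](O[Zn]C)C/C=C(\C)CCO[Si](C)(C)C(C)(C)C | intermediate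
9 | (3S,5E)-8-[(tert-butyldimethylsilyl)oxy]-6-methyloct-5-en-1-yn-3-ol | C#C[C@@H](O)C/C=C(\C)CCO[Si](C)(C)C(C)(C)C | intermediate
10 | bromomagnesium alkoxide of (1Z,3S,5E)-1-(bromomagnesio)-8-[(tert-butyldimethylsilyl)oxy]-2,6-dimethylocta-1,5-dien-3-ol | Br[Mg]/C=C(/C)[C@@H](O[Mg]Br)C/C=C(\C)CCO[Si](C)(C)C(C)(C)C | intermediate
11 | bromomagnesium alkoxide of (1Z,3S,5E)-8-[(tert-butyldimethylsilyl)oxy]-1-iodo-2,6-dimethylocta-1,5-dien-3-ol | I/C=C(/C)[C@@H](O[Mg]Br)C/C=C(\C)CCO[Si](C)(C)C(C)(C)C | intermediate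
12 | (1Z,3S,5E)-8-[(tert-butyldimethylsilyl)oxy]-1-iodo-2,6-dimethylocta-1,5-dien-3-yl 2-methylpropanoate | I/C=C(/C)[C@@H](OC(=O)C(C)C)C/C=C(\C)CCO[Si](C)(C)C(C)(C)C | intermediate
13 | prop-2-enal | C=CC=O | starting material
14 | (3S,4Z,6S,8E)-11-[(tert-butyldimethylsilyl)oxy]-3-hydroxy-5,9-dimethylundeca-1,4,8-trien-6-yl 2-methylpropanoate | C=C[C@H](O)/C=C(/C)[C@@H](OC(=O)C(C)C)C/C=C(\C)CCO[Si](C)(C)C(C)(C)C | intermediate
15 | 2-(bromomethyl)prop-2-enoic acid | OC(=O)C(=C)CBr | starting material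
16 | (3S,4Z,6S,8E)-11-[(tert-butyldimethylsilyl)oxy]-5,9-dimethyl-6-[(2-methylpropanoyl)oxy]undeca-1,4,8-trien-3-yl 2-(bromomethyl)prop-2-enoate | C=C[C@H](OC(=O)C(=C)CBr)/C=C(/C)[C@@H](OC(=O)C(C)C)C/C=C(\C)CCO[Si](C)(C)C(C)(C)C | intermediate
17 | (1Z,3S,5E)-1-[(2R)-4-(bromomethyl)-5-oxo-2,5-dihydrofuran-2-yl]-8-[(tert-butyldimethylsilyl)oxy]-2,6-dimethylocta-1,5-dien-3-yl 2-methylpropanoate | BrCC1=C[C@@H](/C=C(/C)[C@@H](OC(=O)C(C)C)C/C=C(\C)CCO[Si](C)(C)C(C)(C)C)OC1=O | intermediate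
18 | (1Z,3S,5E)-1-[(2R)-4-(bromomethyl)-5-oxo-2,5-dihydrofuran-2-yl]-8-hydroxy-2,6-dimethylocta-1,5-dien-3-yl 2-methylpropanoate | BrCC1=C[C@@H](/C=C(/C)[C@@H](OC(=O)C(C)C)C/C=C(\C)CCO)OC1=O | intermediate
19 | (1Z,3S,5E)-1-[(2R)-4-(bromomethyl)-5-oxo-2,5-dihydrofuran-2-yl]-2,6-dimethyl-8-oxoocta-1,5-dien-3-yl 2-methylpropanoate | BrCC1=C[C@@H](/C=C(/C)[C@@H](OC(=O)C(C)C)C/C=C(\C)CC=O)OC1=O | intermediate
20 | (1Z,3S,5E)-1-[(2R)-4-[(dichlorochromio)methyl]-5-oxo-2,5-dihydrofuran-2-yl]-2,6-dimethyl-8-oxoocta-1,5-dien-3-yl 2-methylpropanoate | Cl[Cr](Cl)CC1=C[C@@H](/C=C(/C)[C@@H](OC(=O)C(C)C)C/C=C(\C)CC=O)OC1=O | intermediate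
21 | (3aR,4S,6E,9S,10Z,11aR)-4-hydroxy-6,10-dimethyl-3-methylidene-2-oxo-2,3,3a,4,5,8,9,11a-octahydrocyclodeca[b]furan-9-yl 2-methylpropanoate | C=C1C(=O)O[C@@H]2/C=C(/C)[C@@H](OC(=O)C(C)C)C/C=C(\C)C[C@H](O)[C@@H]12 | intermediate
22 | (2E)-2-methylbut-2-en-1-ol | C/C=C(\C)CO | starting material
23 | [(2S,3S)-2,3-dimethyloxiran-2-yl]methanol | OC[C@]1(C)O[C@H]1C | intermediate
24 | (2R,3S)-2,3-dimethyloxirane-2-carboxylic acid | OC(=O)[C@]1(C)O[C@H]1C | intermediate
25 | (3aR,4R,6E,9S,10Z,11aR)-6,10-dimethyl-3-methylidene-9-[(2-methylpropanoyl)oxy]-2-oxo-2,3,3a,4,5,8,9,11a-octahydrocyclodeca[b]furan-4-yl (2R,3S)-2,3-dimethyloxirane-2-carboxylate | C=C1C(=O)O[C@@H]2/C=C(/C)[C@@H](OC(=O)C(C)C)C/C=C(\C)C[C@@H](OC(=O)[C@]3(C)O[C@H]3C)[C@@H]12 | intermediate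
26 | (1R,2R,4R,6R,8S,9Z,11R)-4,9-dimethyl-14-methylidene-8-[(2-methylpropanoyl)oxy]-13-oxo-5,12-dioxatricyclo[9.3.0.0(4,6)]tetradec-9-en-2-yl (2R,3S)-2,3-dimethyloxirane-2-carboxylate | C=C1C(=O)O[C@@H]2/C=C(/C)[C@@H](OC(=O)C(C)C)C[C@H]3O[C@]3(C)C[C@@H](OC(=O)[C@]3(C)O[C@H]3C)[C@@H]12 | target

## Step count and risk

Total steps: 14. Longest linear sequence: 12 (steps 1–10, 13, 14); steps 11–12 make the side-chain acid.

**Step 10 (chromium macrocyclisation).** Risks are oligomerisation, β-elimination of the lactone oxygen from the allylmetal, and the wrong C8 epimer. The fallback sets out from 14 and comes back at 25. Esterify 14 with 2-[(trimethylsilyl)methyl]prop-2-enoic acid (carbodiimide, DMAP) to the silylmethyl acrylate ester F1. Ring-closing metathesis gives the allylsilane butenolide F2. PPTS in MeOH removes the primary silyl ether to give alcohol F3, and Dess–Martin oxidation gives aldehyde F4. BF3·OEt2 in CH2Cl2 at −78 °C under high dilution then closes the ring by an intramolecular Hosomi–Sakurai reaction through an open transition state, expected to give the syn (8R) alcohol F5. Steglich esterification of F5 with 24 (retention) gives 25.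

**Step 5 (catalyst-controlled coupling with acrolein).** The risk is low selectivity at C6. The fallback sets out from 12 and comes back at 14. Run the coupling without chiral ligand (CrCl2, cat. NiCl2, DMF) to give 14 mixed about 1:1 with its C6 epimer F6. Sharpless kinetic resolution (Ti(OiPr)4, L-(+)-diisopropyl tartrate, t-BuOOH, −20 °C) epoxidises the vinyl group of the epimer faster to the epoxy alcohol F7, which is removed by chromatography, leaving 14.

**Step 13 (Mitsunobu inversion at C8).** Risks are elimination or sluggish displacement at a hindered ring carbinol. The fallback sets out from 21 and comes back at 25. Convert 21 with ClCH2SO2Cl and pyridine into the chloromethanesulfonate F8, then displace with the caesium salt of 24 (Cs2CO3, 18-crown-6, toluene, 60 °C) in an SN2 reaction with inversion to give 25.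

Further compounds
F1 | step 10 | (3S,4Z,6S,8E)-11-[(tert-butyldimethylsilyl)oxy]-5,9-dimethyl-6-[(2-methylpropanoyl)oxy]undeca-1,4,8-trien-3-yl 2-[(trimethylsilyl)methyl]prop-2-enoate | C=C[C@H](OC(=O)C(=C)C[Si](C)(C)C)/C=C(/C)[C@@H](OC(=O)C(C)C)C/C=C(\C)CCO[Si](C)(C)C(C)(C)C
F2 | step 10 | (1Z,3S,5E)-8-[(tert-butyldimethylsilyl)oxy]-2,6-dimethyl-1-{(2R)-5-oxo-4-[(trimethylsilyl)methyl]-2,5-dihydrofuran-2-yl}octa-1,5-dien-3-yl 2-methylpropanoate | C[Si](C)(C)CC1=C[C@@H](/C=C(/C)[C@@H](OC(=O)C(C)C)C/C=C(\C)CCO[Si](C)(C)C(C)(C)C)OC1=O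
F3 | step 10 | (1Z,3S,5E)-8-hydroxy-2,6-dimethyl-1-{(2R)-5-oxo-4-[(trimethylsilyl)methyl]-2,5-dihydrofuran-2-yl}octa-1,5-dien-3-yl 2-methylpropanoate | C[Si](C)(C)CC1=C[C@@H](/C=C(/C)[C@@H](OC(=O)C(C)C)C/C=C(\C)CCO)OC1=O
F4 | step 10 | (1Z,3S,5E)-2,6-dimethyl-8-oxo-1-{(2R)-5-oxo-4-[(trimethylsilyl)methyl]-2,5-dihydrofuran-2-yl}octa-1,5-dien-3-yl 2-methylpropanoate | C[Si](C)(C)CC1=C[C@@H](/C=C(/C)[C@@H](OC(=O)C(C)C)C/C=C(\C)CC=O)OC1=O
F5 | step 10 | (3aR,4R,6E,9S,10Z,11aR)-4-hydroxy-6,10-dimethyl-3-methylidene-2-oxo-2,3,3a,4,5,8,9,11a-octahydrocyclodeca[b]furan-9-yl 2-methylpropanoate | C=C1C(=O)O[C@@H]2/C=C(/C)[C@@H](OC(=O)C(C)C)C/C=C(\C)C[C@@H](O)[C@@H]12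
F6 | step 5 | (3R,4Z,6S,8E)-11-[(tert-butyldimethylsilyl)oxy]-3-hydroxy-5,9-dimethylundeca-1,4,8-trien-6-yl 2-methylpropanoate | C=C[C@@H](O)/C=C(/C)[C@@H](OC(=O)C(C)C)C/C=C(\C)CCO[Si](C)(C)C(C)(C)C
F7 | step 5 | (1S,2Z,4S,6E)-9-[(tert-butyldimethylsilyl)oxy]-1-hydroxy-3,7-dimethyl-1-[(2R)-oxiran-2-yl]nona-2,6-dien-4-yl 2-methylpropanoate | O[C@@H](/C=C(/C)[C@@H](OC(=O)C(C)C)C/C=C(\C)CCO[Si](C)(C)C(C)(C)C)[C@H]1CO1
F8 | step 13 | (3aS,4S,6E,9S,10Z,11aR)-4-{[(chloromethyl)sulfonyl]oxy}-6,10-dimethyl-3-methylidene-2-oxo-2,3,3a,4,5,8,9,11a-octahydrocyclodeca[b]furan-9-yl 2-methylpropanoate | C=C1C(=O)O[C@@H]2/C=C(/C)[C@@H](OC(=O)C(C)C)C/C=C(\C)C[C@H](OS(=O)(=O)CCl)[C@@H]12
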